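All runs were computed from invented constants.

- You asked two things, and your quick number hangs on one constant that alpha already holds.

| setting | alpha | larch | ash | birch | cedar | alder |
|---|---|---|---|---|---|---|
| substrate | 0.20 M | 0.20 M | 0.30 M | 0.50 M | 0.60 M | 1.0 M |
| coupling partner | 0.68 M | 1.02 M | 1.02 M | 1.02 M | 1.02 M | 1.02 M |
| free catalyst | 34 mM | 34 mM | 34 mM | 34 mM | 34 mM | 34 mM |
| remark | run made earlier |  |  |  |  |  |
| time |  | 4.0 d | 4.0 d | 4.0 d | 4.0 d | 4.0 d |

- alpha (time / h: product / %, substrate / %): 1.00: 0, 96.0; 3.00: 1.0, 88.6; 5.00: 3.7, 82.4; 8.00: 9.3, 74.5; 12.0: 15.4, 63.0; 15.0: 19.7, 56.6; 20.0: 26.0, 45.7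

(scatter of a reading: 0.5 percentage points)

- a reading or a percentage of product counts all its forms, free or not
- the concentration of product that is asked is that of its free form alone
- "hardly changes" means that all values lie within two and a half points (for a concentration: within two and a half percent of the largest)
- a reading of substrate is of its free form alone

1. [product] (only what is free in solution) at the end for larch, ash, birch, cedar, alder, in this order
2. how that number moves from the first to the last of them (hardly changes / rises, then falls / falls, then rises / rises all the way / falls all the way)

- Write the balance of substrate, the limiting reagent, charged below the coupling partner even in alder: whatever alpha reads neither as substrate nor as product sits on the catalyst or in an idle adduct, which holds one substrate and counts as one product.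
- At 3.00 h alpha shows 1.0% product, so I read the gap of 10.4% of the charge as catalyst-held, below the catalyst's share of 17.0%.
- At 20.0 h the gap, less that pool, leaves 17.9% as adduct and 8.10% as free product.
- That gives the parking constant, adduct over free substrate times free product: 24.2 L mol⁻¹, a reading that carries the scatter.
- Each free product then has N = constant × charge × substrate share of adducts beside it, and the balance gives the free share as (whole charge − substrate − pool)/(1 + twice N).
- For larch I keep alpha's decay of 0.0393 h⁻¹, so 2.30% of substrate remains, N is 0.111 and the free share is 71.4%.
- Birch, with the same substrate share, has N of 0.278 and a free share of 60.1%.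
- My assumption for pace is alpha's mean loss scaled by partner, which consumes 0.705 M in the time, above birch's charge but below alder's.
- Alder thus keeps 29.5% of its substrate, N reaches 7.14 and the free share falls to 4.47%.
- My row therefore reads 0.143 M, 0.301 M, 0.0447 M for larch, birch and alder: up, then down.
- Your forecast differs, with 0.115 M, 0.175 M, 0.29 M, 0.34 M, 0.5 M and rises all the way, on the ground that “only about 60% of the substrate lost goes to product”.

    coupling partner + catalyst intermediate A → catalyst intermediate B (k = 0.00440 L mol⁻¹ min⁻¹)
    substrate + free catalyst → catalyst intermediate A (k = 0.0280 L mol⁻¹ min⁻¹)
    catalyst intermediate B → free catalyst + product (k = 0.0140 min⁻¹)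
    substrate + product ⇌ idle adduct, settled at all times (K = 27.0 L mol⁻¹)

- The flasks give 0.128 M, 0.155 M, 0.167 M, 0.157 M, 0.0760 M, so the row rises, then falls, turning at 0.45 M. Alder at 4.00 d holds 17.6% substrate and 43.8% product, bound forms counted. Put the parking constant as read from alpha on those two: my estimate of N is 4.26, so I reckon a free share of 8.32% of the charge, while alder's free product stands at 7.60% of its charge.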